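**Plan**
1. Cuts: the N–O bond of the N-oxide; then the N–C bond of the piperidine at its allylic aminomethine carbon (last ring); then the lactone C–O bond and the C–C bond between the lactone carbinol carbon and the cyclohexane CH. This separates a "west" azabicyclo[3.3.0]octane methyl ketone from an "east" cyclopentene-fused cyclohexenone. The west half is cut at the pyrrolidine (as a pyrrole) and at the quaternary carbon, the east half at the cyclopentene.
2. Forward: bought cyclopentanone → quaternary carbon (Michael) → pyrrole (O-allyl oxime, [3,3] shift, Paal–Knorr) → pyrrolidine (dearomatizing hydrogenation); bought cyclohexenone → cyclopentene annulation; a Mukaiyama aldol joins the halves and closes the δ-lactone; carbonyl reduction; the piperidine is closed last; N-oxidation.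
3. Stereochemistry: two centres come from catalysis (the quaternary carbon and the east ring-fusion CH). The flat pyrrole is hydrogenated from one face (three centres in one event, relayed from the quaternary carbon). The aldol sets the cyclohexane CH and the carbinol carbon from the east ring-fusion centre. Hydride addition anti to the axial α-substituent, then C–N closure with inversion, sets the aminomethine. The N-oxide forms on the only exposed lone pair.
4. Feature that makes the key event possible: the piperidine N–CH carbon is the former enone carbonyl carbon. It is allylic to the cyclopentene C=C and 1,5 to the pyrrolidine nitrogen (through the lactone carbinol carbon and the spiro quaternary carbon), so an activated allylic carbinol can be displaced by that nitrogen in a 6-exo-tet closure.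

Key step: step 13

Assumption: the antipode of each chiral catalyst (steps 1 and 8) is the one that delivers the (S) configuration drawn; the oxime ether of step 2 is carried on as an E/Z mixture, which is of no consequence.

Step 1
Reactants: 1 tert-butyl 2-oxocyclopentane-1-carboxylate; 2 methyl acrylate
Product: 3 tert-butyl (1S)-1-(3-methoxy-3-oxopropyl)-2-oxocyclopentane-1-carboxylate
Conditions: chiral N-spiro binaphthyl quaternary ammonium bromide (1 mol %), K2CO3, toluene, −40 °C
Reagents that add atoms: none
Why: Phase-transfer-catalysed enantioselective Michael addition of a cyclic β-keto ester, in which the chiral ammonium enolate ion pair exposes one face to the acrylate and sets the quaternary stereocentre that later controls the west half.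

Step 2
Reactants: 3 tert-butyl (1S)-1-(3-methoxy-3-oxopropyl)-2-oxocyclopentane-1-carboxylate; 4 O-allylhydroxylamine hydrochloride
Product: 5 tert-butyl (1S)-2-[(allyloxy)imino]-1-(3-methoxy-3-oxopropyl)cyclopentane-1-carboxylate
Conditions: NaOAc, MeOH, 50 °C
Reagents that add atoms: none
Why: Oxime ether formation at the only ketone; no stereocentre is formed, and the non-enolizable quaternary carbon leaves the ring CH2 as the only site for later tautomerization.

Step 3
Reactants: 5 tert-butyl (1S)-2-[(allyloxy)imino]-1-(3-methoxy-3-oxopropyl)cyclopentane-1-carboxylate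
Product: 7 tert-butyl (6S)-6-(3-methoxy-3-oxopropyl)-3-methyl-1,4,5,6-tetrahydrocyclopenta[b]pyrrole-6-carboxylate, via O-(prop-1-enyl) oxime 6 (not isolated)
Conditions: [Ir(cod)Cl]2 (5 mol %), AgOTf (10 mol %), NaBH4 (10 mol %), THF, rt, then 75 °C
Reagents that add atoms: none
Why: An iridium hydride isomerizes the O-allyl to the O-(prop-1-enyl) oxime, whose ene-hydroxylamine tautomer undergoes a [3,3]-sigmatropic shift to a 1,4-imino aldehyde that closes by Paal–Knorr condensation (O-vinyl oxime route to pyrroles), placing the methyl group at C3 without touching the quaternary centre.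

Step 4
Reactants: 7 tert-butyl (6S)-6-(3-methoxy-3-oxopropyl)-3-methyl-1,4,5,6-tetrahydrocyclopenta[b]pyrrole-6-carboxylate
Product: 8 di-tert-butyl (6S)-6-(3-methoxy-3-oxopropyl)-3-methyl-5,6-dihydrocyclopenta[b]pyrrole-1,6(4H)-dicarboxylate
Conditions: Boc2O, DMAP (cat.), MeCN, rt
Reagents that add atoms: di-tert-butyl dicarbonate CC(C)(C)OC(=O)OC(=O)OC(C)(C)C
Why: DMAP-catalysed N-acylation of the pyrrole; the carbamate lowers the aromatic stabilization and blocks imine–enamine tautomerism, so the hydrogenation that follows should be clean.

Step 5
Reactants: 8 di-tert-butyl (6S)-6-(3-methoxy-3-oxopropyl)-3-methyl-5,6-dihydrocyclopenta[b]pyrrole-1,6(4H)-dicarboxylate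
Product: 9 di-tert-butyl (3S,3aR,6S,6aS)-6-(3-methoxy-3-oxopropyl)-3-methylhexahydrocyclopenta[b]pyrrole-1,6(2H)-dicarboxylate
Conditions: H2 (40 bar), 5% Rh/Al2O3, MeOH, rt
Reagents that add atoms: none
Why: Heterogeneous dearomatizing hydrogenation of an N-Boc pyrrole delivers all hydrogens from one face (all-cis C3–H, C3a–H, C6a–H), and adsorption should occur opposite the tert-butyl ester on the adjacent quaternary carbon, so three stereocentres are relayed from C6 in one event with the C3 methyl on the concave face.

Step 6
Reactants: 9 di-tert-butyl (3S,3aR,6S,6aS)-6-(3-methoxy-3-oxopropyl)-3-methylhexahydrocyclopenta[b]pyrrole-1,6(2H)-dicarboxylate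
Product: 11 (3S,3aR,6S,6aS)-1-[(allyloxy)carbonyl]-6-(3-methoxy-3-oxopropyl)-3-methyloctahydrocyclopenta[b]pyrrole-6-carboxylic acid, via amino acid trifluoroacetate 10 (not isolated)
Conditions: TFA, CH2Cl2, 0 °C to rt; concentrate; allyl chloroformate, NaHCO3, THF/H2O, 0 °C
Reagents that add atoms: allyl chloroformate C=CCOC(Cl)=O
Why: Acidolysis removes both tert-butyl groups (carbamate and ester) but not the methyl ester, and Schotten–Baumann acylation re-protects nitrogen as the allyl carbamate, which tolerates the later Lewis-acidic and reducing steps and comes off under neutral conditions.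

Step 7
Reactants: 11 (3S,3aR,6S,6aS)-1-[(allyloxy)carbonyl]-6-(3-methoxy-3-oxopropyl)-3-methyloctahydrocyclopenta[b]pyrrole-6-carboxylic acid
Product: 13 allyl (3S,3aR,6S,6aS)-6-acetyl-6-(3-methoxy-3-oxopropyl)-3-methylhexahydrocyclopenta[b]pyrrole-1(2H)-carboxylate, via acid chloride 12 (not isolated)
Conditions: (COCl)2, DMF (cat.), CH2Cl2, 0 °C; concentrate; MeMgBr, Fe(acac)3 (3 mol %), THF, −78 °C
Reagents that add atoms: methylmagnesium bromide C[Mg]Br
Why: Acid chloride formation followed by iron-catalysed acylative cross-coupling with a Grignard reagent stops at the ketone and tolerates the methyl ester and the carbamate, giving the methyl ketone whose carbonyl carbon becomes the lactone carbinol carbon.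

Step 8
Reactants: 14 cyclohex-2-en-1-one; 15 2-(2-bromoethyl)-1,3-dioxolane
Product: 17 (3S)-3-[2-(1,3-dioxolan-2-yl)ethyl]cyclohexan-1-one, via Grignard reagent 16 (not isolated)
Conditions: Mg, THF, 25 °C; then CuCl (5 mol %), TaniaPhos ferrocenyl diphosphine (6 mol %), 14, Et2O, −60 °C; aq. NH4Cl
Reagents that add atoms: none
Why: Copper-catalysed asymmetric conjugate addition of a Grignard reagent to a cyclic enone with a chiral ferrocenyl diphosphine sets C3, the future ring-fusion CH of the east half, by catalyst control.

Step 9
Reactants: 17 (3S)-3-[2-(1,3-dioxolan-2-yl)ethyl]cyclohexan-1-one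
Product: 19 (7aS)-1,2,5,6,7,7a-hexahydro-4H-inden-4-one, via keto aldehyde 18 (not isolated)
Conditions: 2 M HCl, THF, 60 °C
Reagents that add atoms: none
Why: Acid unveils the aldehyde, and intramolecular aldol condensation of ketone C2 with it forms the cyclopentene ring conjugated with the carbonyl (cyclopentene annulation); the stereocentre is not enolizable in the product and is retained.

Step 10
Reactants: 19 (7aS)-1,2,5,6,7,7a-hexahydro-4H-inden-4-one
Product: 20 trimethyl{[(7aR)-2,6,7,7a-tetrahydro-1H-inden-4-yl]oxy}silane
Conditions: LiN(iPr)2, THF, −78 °C; TMSCl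
Reagents that add atoms: chlorotrimethylsilane C[Si](C)(C)Cl
Why: Kinetic deprotonation of the enone at the α′ CH2 and O-silylation give the cross-conjugated 2-silyloxydiene, whose only nucleophilic carbon is C5 (the descriptor changes by priority only).

Step 11
Reactants: 13 allyl (3S,3aR,6S,6aS)-6-acetyl-6-(3-methoxy-3-oxopropyl)-3-methylhexahydrocyclopenta[b]pyrrole-1(2H)-carboxylate; 20 trimethyl{[(7aR)-2,6,7,7a-tetrahydro-1H-inden-4-yl]oxy}silane
Product: 22 Alloc-protected spirolactone enone, via aldol adduct 21 (not isolated)
Conditions: TiCl4, CH2Cl2, −78 °C, then 0 °C; H2O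
Reagents that add atoms: none
Why: Mukaiyama aldol addition to the TiCl4-activated methyl ketone, then lactonization of the titanium alkoxide on the methyl ester (which also prevents retro-aldol); the C–C bond should form axially on the enol ether face opposite the pseudo-axial C7a–H, and an open antiperiplanar transition state with the quaternary substituent of the ketone over the enol ether hydrogen and not over the ring CH2 should set the carbinol carbon, so both new stereocentres are relayed from C7a.

Step 12
Reactants: 22 Alloc-protected spirolactone enone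
Product: 23 Alloc-protected allylic alcohol
Conditions: NaBH4, CeCl3·7H2O, MeOH/THF, −78 °C
Reagents that add atoms: none
Why: Luche 1,2-reduction of the enone, in which hydride adds to the carbonyl face opposite the axial lactone-bearing substituent on the α-carbon and gives the allylic alcohol cis to that substituent, while lactone and carbamate are inert.

Step 13
Reactants: 23 Alloc-protected allylic alcohol
Product: 25 N-deoxy hexacyclic amine, via amino alcohol 24 (not isolated)
Conditions: Pd(PPh3)4 (5 mol %), Et2NH, CH2Cl2, rt; concentrate; PPh3, DIAD, THF, 0 °C to rt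
Reagents that add atoms: none
Why: Zerovalent palladium ionizes the allyl carbamate, diethylamine captures the allyl group and decarboxylation frees the secondary amine 24; triphenylphosphine and the azodicarboxylate then turn the allylic hydroxyl into an alkoxyphosphonium leaving group that the nitrogen displaces from the rear (intramolecular Mitsunobu cyclodehydration of an amino alcohol is the closest known reaction type). The piperidine closes in the 6-exo-tet mode as the last ring. The one new stereocentre, the aminomethine carbon, is set by inversion of the carbinol from step 12, which places nitrogen trans to the lactone-bearing substituent (trans ring fusion); hydride reduction of the corresponding cyclic iminium ion is not expected to give this relationship, because the face it needs is shielded. The step needs SN2 substitution in preference to ionization to the allyl cation (which would close to the cis-fused epimer), to SN2′ attack and to elimination. This should be secured by the non-ionizing conditions with a neutral phosphine oxide leaving group, by the allylic activation of the C–O bond, by the six-membered transition state with nitrogen 1,5 to the carbinol carbon (attack at the far allyl terminus would need an eight-membered ring), and by the absence of any other nucleophile that can reach that carbon.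

Step 14
Reactants: 25 N-deoxy hexacyclic amine
Product: 26 target N-oxide CNP0566793.5
Conditions: mCPBA (1.0 equiv), CH2Cl2, −20 °C
Reagents that add atoms: 3-chloroperoxybenzoic acid OOC(=O)c1cccc(Cl)c1
Why: Peracid N-oxidation of the tertiary amine is much faster than epoxidation of the trisubstituted alkene, and the nitrogen lone pair is held on the face cis to the angular N–CH hydrogen by the three rings that share it, so a single N-oxide diastereomer should form.

**Compound list**
1 | tert-butyl 2-oxocyclopentane-1-carboxylate | O=C1CCCC1C(=O)OC(C)(C)C | starting material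
2 | methyl acrylate | C=CC(=O)OC | starting material
3 | tert-butyl (1S)-1-(3-methoxy-3-oxopropyl)-2-oxocyclopentane-1-carboxylate | O=C1CCC[C@@]1(CCC(=O)OC)C(=O)OC(C)(C)C | intermediate
4 | O-allylhydroxylamine hydrochloride | C=CCON.Cl | starting material
5 | tert-butyl (1S)-2-[(allyloxy)imino]-1-(3-methoxy-3-oxopropyl)cyclopentane-1-carboxylate (E/Z mixture) | C=CCON=C1CCC[C@@]1(CCC(=O)OC)C(=O)OC(C)(C)C | intermediate
6 | tert-butyl (1S)-1-(3-methoxy-3-oxopropyl)-2-[(prop-1-en-1-yloxy)imino]cyclopentane-1-carboxylate | CC=CON=C1CCC[C@@]1(CCC(=O)OC)C(=O)OC(C)(C)C | intermediate (not isolated)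
7 | tert-butyl (6S)-6-(3-methoxy-3-oxopropyl)-3-methyl-1,4,5,6-tetrahydrocyclopenta[b]pyrrole-6-carboxylate | Cc1c[nH]c2c1CC[C@@]2(CCC(=O)OC)C(=O)OC(C)(C)C | intermediate
8 | di-tert-butyl (6S)-6-(3-methoxy-3-oxopropyl)-3-methyl-5,6-dihydrocyclopenta[b]pyrrole-1,6(4H)-dicarboxylate | Cc1cn(C(=O)OC(C)(C)C)c2c1CC[C@@]2(CCC(=O)OC)C(=O)OC(C)(C)C | intermediate
9 | di-tert-butyl (3S,3aR,6S,6aS)-6-(3-methoxy-3-oxopropyl)-3-methylhexahydrocyclopenta[b]pyrrole-1,6(2H)-dicarboxylate (cis-fused; C3–H, C3a–H and C6a–H all cis and on the face of the ester side chain) | C[C@@H]1CN(C(=O)OC(C)(C)C)[C@H]2[C@@H]1CC[C@@]2(CCC(=O)OC)C(=O)OC(C)(C)C | intermediate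
10 | (3S,3aR,6S,6aS)-6-(3-methoxy-3-oxopropyl)-3-methyloctahydrocyclopenta[b]pyrrole-6-carboxylic acid, trifluoroacetate salt | C[C@@H]1CN[C@H]2[C@@H]1CC[C@@]2(CCC(=O)OC)C(=O)O.OC(=O)C(F)(F)F | intermediate (not isolated)
11 | (3S,3aR,6S,6aS)-1-[(allyloxy)carbonyl]-6-(3-methoxy-3-oxopropyl)-3-methyloctahydrocyclopenta[b]pyrrole-6-carboxylic acid | C[C@@H]1CN(C(=O)OCC=C)[C@H]2[C@@H]1CC[C@@]2(CCC(=O)OC)C(=O)O | intermediate
12 | acid chloride of 11 | C[C@@H]1CN(C(=O)OCC=C)[C@H]2[C@@H]1CC[C@@]2(CCC(=O)OC)C(=O)Cl | intermediate (not isolated)
13 | allyl (3S,3aR,6S,6aS)-6-acetyl-6-(3-methoxy-3-oxopropyl)-3-methylhexahydrocyclopenta[b]pyrrole-1(2H)-carboxylate | C[C@@H]1CN(C(=O)OCC=C)[C@H]2[C@@H]1CC[C@@]2(CCC(=O)OC)C(C)=O | intermediate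
14 | cyclohex-2-en-1-one | O=C1C=CCCC1 | starting material
15 | 2-(2-bromoethyl)-1,3-dioxolane | BrCCC1OCCO1 | starting material
16 | [2-(1,3-dioxolan-2-yl)ethyl]magnesium bromide | Br[Mg]CCC1OCCO1 | intermediate (not isolated)
17 | (3S)-3-[2-(1,3-dioxolan-2-yl)ethyl]cyclohexan-1-one | O=C1C[C@H](CCC2OCCO2)CCC1 | intermediate
18 | 3-[(1S)-3-oxocyclohexyl]propanal | O=C1C[C@H](CCC=O)CCC1 | intermediate (not isolated)
19 | (7aS)-1,2,5,6,7,7a-hexahydro-4H-inden-4-one | O=C1CCC[C@H]2CCC=C12 | intermediate
20 | trimethyl{[(7aR)-2,6,7,7a-tetrahydro-1H-inden-4-yl]oxy}silane | C[Si](C)(C)OC1=CCC[C@H]2CCC=C12 | intermediate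
21 | aldol adduct: 13 in which the acetyl carbon has become C(CH3)(OH) bonded to C5 of the indenone 19 (C5–H cis to C7a–H); methyl ester still open | C[C@@H]1CN(C(=O)OCC=C)[C@H]2[C@@H]1CC[C@@]2(CCC(=O)OC)[C@](C)(O)[C@H]1CC[C@H]2CCC=C2C1=O | intermediate (not isolated)
22 | Alloc-protected spirolactone enone: δ-lactone (tetrahydropyran-2-one) whose C5 is the spiro carbon C6 of the azabicycle of 13; its O-bearing C6 carries CH3 and C5 of the indenone of 19; indenone C5–H cis to C7a–H; carbinol carbon configured as in 26 | C[C@@H]1CN(C(=O)OCC=C)[C@H]2[C@@H]1CC[C@]23CCC(=O)O[C@]3(C)[C@H]1CC[C@H]2CCC=C2C1=O | intermediate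
23 | Alloc-protected allylic alcohol: 22 with the indenone C4 carbonyl reduced to CH–OH; OH cis to the lactone-bearing substituent at C5 (C4–H cis to C5–H) | C[C@@H]1CN(C(=O)OCC=C)[C@H]2[C@@H]1CC[C@]23CCC(=O)O[C@]3(C)[C@H]1CC[C@H]2CCC=C2[C@H]1O | intermediate
24 | amino alcohol: 23 without the allyloxycarbonyl group (free pyrrolidine N–H) | C[C@@H]1CN[C@H]2[C@@H]1CC[C@]23CCC(=O)O[C@]3(C)[C@H]1CC[C@H]2CCC=C2[C@H]1O | intermediate (not isolated)
25 | N-deoxy hexacyclic amine: 26 without the N-oxide oxygen (N bonded to the former carbinol carbon with inversion; aminomethine H trans to the adjacent ring-fusion H) | C[C@@H]1CN2[C@H]3C4=CCC[C@@H]4CC[C@@H]3[C@@]3(C)OC(=O)CC[C@]34CC[C@H]1[C@@H]42 | intermediate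
26 | CNP0566793.5, the N-oxide of 25 (oxygen cis to the angular N–CH hydrogen) | C[C@@H]1C[N@+]2([O-])[C@H]3C4=CCC[C@@H]4CC[C@@H]3[C@@]3(C)OC(=O)CC[C@]34CC[C@H]1[C@@H]42 | target

**Count and risks**
Total step count: 14. Longest linear sequence: 11 steps (1–7, then 11–14); the east branch (8–10) joins at step 11.

Step 11 (fragment union). What may go wrong: addition to the ketone next to a quaternary carbon may be slower than desilylation of the enol ether; the facial preferences of the two chiral partners may be mismatched, giving poor control at the carbinol carbon; retro-aldol cleavage or β-elimination may occur before lactonization.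

Step 13 (key step). What may go wrong: ionization of the activated allylic carbinol, with loss of stereochemical integrity and closure to the cis-fused epimer; elimination to a diene; a slow displacement next to the fully substituted carbinol carbon, allowing alkylation of the hydrazide instead. Fallback: it sets out from 22 and uses a π-allyl closure with net retention instead of an SN2 closure with inversion. CBS reduction with the oxazaborolidine enantiomer that delivers hydride to the other carbonyl face gives the epimeric Alloc-protected allylic alcohol F1 (OH trans to the lactone-bearing substituent). Pd(PPh3)4 and Et2NH remove the allyl carbamate to give the epimeric amino alcohol F2. Palladium-catalysed dehydrative allylic amination (Pd(PPh3)4, Et3B, THF; Tsuji–Trost type, ionization and attack each with inversion) then closes the piperidine at the same allyl terminus, and the route is rejoined at 25.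

Step 5 (pyrrole hydrogenation). What may go wrong: poor facial discrimination between the tert-butyl ester and the ester side chain on the quaternary carbon, or incomplete reduction of the tetrasubstituted pyrrole. Fallback: it sets out from 8 and moves the stereocontrol from the substrate to the catalyst. Homogeneous asymmetric hydrogenation of the N-Boc pyrrole with Ru(η3-methallyl)2(cod) and the trans-chelating bisphosphine PhTRAP (ligand enantiomer chosen for the required face) gives the all-cis pyrrolidine directly, and the route is rejoined at 9; no new compound is made.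

**Further compounds**
F1 | step 13 | C4 epimer of 23 (Alloc-protected allylic alcohol, OH trans to the lactone-bearing substituent) | C[C@@H]1CN(C(=O)OCC=C)[C@H]2[C@@H]1CC[C@]23CCC(=O)O[C@]3(C)[C@H]1CC[C@H]2CCC=C2[C@@H]1O
F2 | step 13 | C4 epimer of 24 (amino alcohol) | C[C@@H]1CN[C@H]2[C@@H]1CC[C@]23CCC(=O)O[C@]3(C)[C@H]1CC[C@H]2CCC=C2[C@@H]1O
F0 | step 5 | none | none
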